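**Retrosynthetic overview**
1. Target 21 ⇐ tris-MOM flavan 20 (global MOM removal). The pyran ring is closed by aryl C8a–O bond formation from the (S)-chloro alcohol 19, which leaves C2 untouched.
2. 19 ⇐ (S)-benzylic carbamate 18 ⇐ key C2–C1' bond: the carbinol carbon of primary carbamate 15 is used as an enantioenriched α-oxy carbanion (sparteine-mediated lithiation, then zinc, then Pd) against aryl bromide 5. This step sets C2.
3. 15 ⇐ B-alkyl Suzuki coupling of hydroborated allyl carbamate 11 with bromochloroarene 8 (from 5-chloro-2-methoxyphenol), then lithiation between Cl and OMOM and prenylation.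
4. 5 ⇐ 4-bromocatechol: bis-MOM ether, lithiation between Br and OMOM, prenylation.
5. Ring order: rings A and B come from the aromatic starting materials; ring C (the pyran) is the only ring formed, in step 10.

Assumption: the only stereocentre (C2 of the chroman) is (S), as read from the SMILES; (+)-sparteine is taken as commercially available.

**Step 1**
Reactants: 1 4-bromobenzene-1,2-diol (4-bromocatechol)
Product: 2 4-bromo-1,2-bis(methoxymethoxy)benzene
Conditions: MOMCl (2.5 equiv), i-Pr2NEt (3 equiv), CH2Cl2, 0 °C → rt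
Reagents that add atoms: chloromethyl methyl ether, COCCl
Why: Williamson-type O-alkylation of both phenols gives MOM ethers that direct the next lithiation and survive the organolithium, hydride and palladium steps.

**Step 2**
Reactants: 2 4-bromo-1,2-bis(methoxymethoxy)benzene; 3 1-bromo-3-methylbut-2-ene (prenyl bromide)
Product: 5 1-bromo-3,4-bis(methoxymethoxy)-2-(3-methylbut-2-en-1-yl)benzene, via aryllithium 4 (not isolated)
Conditions: LiN(i-Pr)2 (1.1 equiv), THF, −78 °C, 1 h; then CuBr·SMe2 (10 mol%), 3 (1.4 equiv), −78 → −30 °C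
Reagents that add atoms: none
Why: Directed ortho-metalation with an amide base (no Br/Li exchange) removes the proton flanked by Br and OMOM, and copper-catalysed SN2 allylation of this hindered aryl metal gives the linear prenyl arene at a temperature below benzyne formation.

**Step 3**
Reactants: 6 5-chloro-2-methoxyphenol
Product: 7 4-bromo-5-chloro-2-methoxyphenol
Conditions: NBS (1.0 equiv), MeCN, 0 °C
Reagents that add atoms: N-bromosuccinimide, O=C1CCC(=O)N1Br
Why: Electrophilic aromatic bromination goes para to the free phenol, the most activated and least hindered position (para to OMe is blocked by Cl).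

**Step 4**
Reactants: 7 4-bromo-5-chloro-2-methoxyphenol
Product: 8 1-bromo-2-chloro-5-methoxy-4-(methoxymethoxy)benzene
Conditions: MOMCl (1.3 equiv), i-Pr2NEt (1.6 equiv), CH2Cl2, 0 °C → rt
Reagents that add atoms: chloromethyl methyl ether, COCCl
Why: Phenol O-alkylation masks the future 7-OH and installs the group that, together with Cl, will direct the ring-A lithiation.

**Step 5**
Reactants: 9 prop-2-en-1-ol (allyl alcohol); 10 N,N-diisopropylcarbamoyl chloride
Product: 11 prop-2-en-1-yl N,N-diisopropylcarbamate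
Conditions: Et3N (1.5 equiv), DMAP (cat.), CH2Cl2, reflux
Reagents that add atoms: none
Why: O-acylation with the hindered carbamoyl chloride gives the base-stable Hoppe carbamate that will later direct the α-lithiation.

**Step 6**
Reactants: 11 prop-2-en-1-yl N,N-diisopropylcarbamate; 8 1-bromo-2-chloro-5-methoxy-4-(methoxymethoxy)benzene
Product: 13 3-[2-chloro-5-methoxy-4-(methoxymethoxy)phenyl]propyl N,N-diisopropylcarbamate, via alkylborane 12 (not isolated)
Conditions: 9-BBN-H (1.1 equiv), THF, 0 °C → rt; then 8, PdCl2(dppf) (3 mol%), 3 M aq NaOH, THF, 65 °C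
Reagents that add atoms: none
Why: Anti-Markovnikov hydroboration followed by B-alkyl Suzuki–Miyaura coupling attaches the three-carbon chain at C–Br only, because oxidative addition into the C–Cl bond is much slower.

**Step 7**
Reactants: 13 3-[2-chloro-5-methoxy-4-(methoxymethoxy)phenyl]propyl N,N-diisopropylcarbamate; 3 1-bromo-3-methylbut-2-ene
Product: 15 3-[2-chloro-5-methoxy-4-(methoxymethoxy)-3-(3-methylbut-2-en-1-yl)phenyl]propyl N,N-diisopropylcarbamate, via aryllithium 14 (not isolated)
Conditions: lithium 2,2,6,6-tetramethylpiperidide (1.2 equiv), THF, −78 °C, 1.5 h; then CuBr·SMe2 (10 mol%), 3 (1.4 equiv), −78 → −30 °C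
Reagents that add atoms: none
Why: Directed ortho-metalation takes the only ring proton flanked by Cl and OMOM (the amide base does not touch the alkyl carbamate), and copper-catalysed SN2 allylation then installs the ring-A prenyl group.

**Step 8 (key step)**
Reactants: 15 3-[2-chloro-5-methoxy-4-(methoxymethoxy)-3-(3-methylbut-2-en-1-yl)phenyl]propyl N,N-diisopropylcarbamate; 5 1-bromo-3,4-bis(methoxymethoxy)-2-(3-methylbut-2-en-1-yl)benzene
Product: 18 (1S)-1-[3,4-bis(methoxymethoxy)-2-(3-methylbut-2-en-1-yl)phenyl]-3-[2-chloro-5-methoxy-4-(methoxymethoxy)-3-(3-methylbut-2-en-1-yl)phenyl]propyl N,N-diisopropylcarbamate, via lithiated carbamate 16 (not isolated), via alkylzinc chloride 17 (not isolated)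
Conditions: 15 (1.3 equiv), s-BuLi (1.3 equiv), (+)-sparteine (1.3 equiv), Et2O, −78 °C, 5 h; ZnCl2 (1.4 equiv, THF), −78 °C → rt; then 5 (1.0 equiv), Pd(OAc)2 (5 mol%), t-Bu3P·HBF4 (6 mol%), rt, 16 h
Reagents that add atoms: none
Why: Hoppe asymmetric deprotonation with s-BuLi/(+)-sparteine removes the pro-R α-proton to give the configurationally stable (R)-α-oxy carbanion 16, which makes the normally electrophilic carbinol carbon a nucleophile; Li→Zn exchange and Pd-catalysed Negishi coupling with aryl bromide 5 both proceed with retention, so the aryl group takes the place of lithium and C2 is set as (S), while the di-ortho-substituted aryl chloride reacts far more slowly than the bromide.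

**Step 9**
Reactants: 18 the (1S)-carbamate
Product: 19 (1S)-1-[3,4-bis(methoxymethoxy)-2-(3-methylbut-2-en-1-yl)phenyl]-3-[2-chloro-5-methoxy-4-(methoxymethoxy)-3-(3-methylbut-2-en-1-yl)phenyl]propan-1-ol
Conditions: LiAlH4 (4 equiv), THF, reflux; Fieser work-up
Reagents that add atoms: none
Why: Hydride reduction of the carbamate carbonyl releases the secondary alkoxide without touching the C2–O bond, so the (S) configuration is kept; the aryl chloride, MOM ethers and prenyl groups are inert to LiAlH4.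

**Step 10**
Reactants: 19 the (1S)-chloro alcohol
Product: 20 (2S)-2-[3,4-bis(methoxymethoxy)-2-(3-methylbut-2-en-1-yl)phenyl]-6-methoxy-7-(methoxymethoxy)-8-(3-methylbut-2-en-1-yl)-3,4-dihydro-2H-chromene
Conditions: [Pd(allyl)Cl]2 (2.5 mol%), RockPhos (6 mol%), Cs2CO3 (1.5 equiv), toluene, 90 °C
Reagents that add atoms: none
Why: Buchwald-type palladium-catalysed intramolecular C–O coupling (oxidative addition into Ar–Cl, alkoxide exchange, six-membered-ring C–O reductive elimination from a bulky biarylphosphine complex) closes ring C through the aryl carbon, so the C2–O bond is never broken and C2 stays (S).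

**Step 11**
Reactants: 20 the (2S)-tris-MOM flavan
Product: 21 (2S)-2-[3,4-dihydroxy-2-(3-methylbut-2-en-1-yl)phenyl]-7-hydroxy-6-methoxy-8-(3-methylbut-2-en-1-yl)-3,4-dihydro-2H-chromene (target)
Conditions: conc. aq HCl (cat.), degassed MeOH, 40 °C
Reagents that add atoms: none
Why: Acid-catalysed acetal exchange with methanol removes the three aryl MOM ethers under conditions mild enough to leave the o-prenyl phenols uncyclised and the benzylic ether at C2 intact.

**Compound list**
1 | 4-bromobenzene-1,2-diol (4-bromocatechol) | Oc1ccc(Br)cc1O | starting material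
2 | 4-bromo-1,2-bis(methoxymethoxy)benzene | COCOc1ccc(Br)cc1OCOC | intermediate
3 | 1-bromo-3-methylbut-2-ene (prenyl bromide) | CC(C)=CCBr | starting material
4 | [6-bromo-2,3-bis(methoxymethoxy)phenyl]lithium | [Li]c1c(Br)ccc(OCOC)c1OCOC | intermediate
5 | 1-bromo-3,4-bis(methoxymethoxy)-2-(3-methylbut-2-en-1-yl)benzene | COCOc1ccc(Br)c(CC=C(C)C)c1OCOC | intermediate
6 | 5-chloro-2-methoxyphenol | COc1ccc(Cl)cc1O | starting material
7 | 4-bromo-5-chloro-2-methoxyphenol | COc1cc(Br)c(Cl)cc1O | intermediate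
8 | 1-bromo-2-chloro-5-methoxy-4-(methoxymethoxy)benzene | COCOc1cc(Cl)c(Br)cc1OC | intermediate
9 | prop-2-en-1-ol (allyl alcohol) | C=CCO | starting material
10 | N,N-diisopropylcarbamoyl chloride | CC(C)N(C(C)C)C(=O)Cl | starting material
11 | prop-2-en-1-yl N,N-diisopropylcarbamate | C=CCOC(=O)N(C(C)C)C(C)C | intermediate
12 | 3-(9-borabicyclo[3.3.1]nonan-9-yl)propyl N,N-diisopropylcarbamate | CC(C)N(C(C)C)C(=O)OCCCB1C2CCCC1CCC2 | intermediate
13 | 3-[2-chloro-5-methoxy-4-(methoxymethoxy)phenyl]propyl N,N-diisopropylcarbamate | COCOc1cc(Cl)c(CCCOC(=O)N(C(C)C)C(C)C)cc1OC | intermediate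
14 | {2-chloro-3-[3-(diisopropylcarbamoyloxy)propyl]-5-methoxy-6-(methoxymethoxy)phenyl}lithium | COCOc1c([Li])c(Cl)c(CCCOC(=O)N(C(C)C)C(C)C)cc1OC | intermediate
15 | 3-[2-chloro-5-methoxy-4-(methoxymethoxy)-3-(3-methylbut-2-en-1-yl)phenyl]propyl N,N-diisopropylcarbamate | COCOc1c(CC=C(C)C)c(Cl)c(CCCOC(=O)N(C(C)C)C(C)C)cc1OC | intermediate
16 | (1R)-1-lithio-3-[2-chloro-5-methoxy-4-(methoxymethoxy)-3-(3-methylbut-2-en-1-yl)phenyl]propyl N,N-diisopropylcarbamate (sparteine complex) | CC(C)N(C(C)C)C(=O)O[C@H]([Li])CCc1cc(OC)c(OCOC)c(CC=C(C)C)c1Cl | intermediate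
17 | (1R)-1-(chlorozincio)-3-[2-chloro-5-methoxy-4-(methoxymethoxy)-3-(3-methylbut-2-en-1-yl)phenyl]propyl N,N-diisopropylcarbamate | CC(C)N(C(C)C)C(=O)O[C@H]([Zn]Cl)CCc1cc(OC)c(OCOC)c(CC=C(C)C)c1Cl | intermediate
18 | (1S)-1-[3,4-bis(methoxymethoxy)-2-(3-methylbut-2-en-1-yl)phenyl]-3-[2-chloro-5-methoxy-4-(methoxymethoxy)-3-(3-methylbut-2-en-1-yl)phenyl]propyl N,N-diisopropylcarbamate | CC(C)N(C(C)C)C(=O)O[C@H](c1ccc(OCOC)c(OCOC)c1CC=C(C)C)CCc1cc(OC)c(OCOC)c(CC=C(C)C)c1Cl | intermediate
19 | (1S)-1-[3,4-bis(methoxymethoxy)-2-(3-methylbut-2-en-1-yl)phenyl]-3-[2-chloro-5-methoxy-4-(methoxymethoxy)-3-(3-methylbut-2-en-1-yl)phenyl]propan-1-ol | O[C@H](c1ccc(OCOC)c(OCOC)c1CC=C(C)C)CCc1cc(OC)c(OCOC)c(CC=C(C)C)c1Cl | intermediate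
20 | (2S)-2-[3,4-bis(methoxymethoxy)-2-(3-methylbut-2-en-1-yl)phenyl]-6-methoxy-7-(methoxymethoxy)-8-(3-methylbut-2-en-1-yl)-3,4-dihydro-2H-chromene | COc1cc2c(c(CC=C(C)C)c1OCOC)O[C@H](c1ccc(OCOC)c(OCOC)c1CC=C(C)C)CC2 | intermediate
21 | (2S)-2-[3,4-dihydroxy-2-(3-methylbut-2-en-1-yl)phenyl]-7-hydroxy-6-methoxy-8-(3-methylbut-2-en-1-yl)-3,4-dihydro-2H-chromene | COc1cc2c(c(CC=C(C)C)c1O)O[C@H](c1ccc(O)c(O)c1CC=C(C)C)CC2 | target

**Step count**
Total: 11 steps. Longest linear sequence: 8 steps (3, 4, 6, 7, 8, 9, 10, 11).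

**Three steps most likely to fail, with fallbacks**

Step 8 is the weakest point. The secondary α-carbamoyloxy alkylzinc must couple with an ortho-prenylated aryl bromide. Competing paths are lateral lithiation at the ring-A prenyl CH2, β-hydride elimination at palladium, and intramolecular coupling onto the aryl chloride to give an indanyl carbamate. The fallback keeps the same lithiated carbamate 16 but makes the C2–aryl bond by a boronate 1,2-shift. It sets out from 5 and 15 and comes back at 19, so step 9 is no longer needed.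
- Bromide 5 is converted by Br/Li exchange (n-BuLi, THF, −78 °C) and 2-isopropoxy-4,4,5,5-tetramethyl-1,3,2-dioxaborolane into 2-[3,4-bis(methoxymethoxy)-2-(3-methylbut-2-en-1-yl)phenyl]-4,4,5,5-tetramethyl-1,3,2-dioxaborolane F1.
- F1 is added at −78 °C to 16 (generated from 15 with s-BuLi/(+)-sparteine as before) to give, with retention, the lithium boronate complex F2.
- Warming with MgBr2·OEt2/MeOH triggers stereospecific 1,2-aryl migration with loss of the carbamate (inversion at carbon) to the (S)-benzylic pinacol boronic ester F3.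
- NaOH/H2O2 oxidation (retention) gives alcohol 19 with the same (S) configuration as the main route.

Step 10 may fail because the aryl chloride is di-ortho-substituted and electron-rich, and the secondary benzylic alkoxide on palladium can undergo β-hydride elimination to the ketone. The fallback replaces the reductive elimination at palladium by a copper-mediated oxidative etherification. It sets out from 19 and comes back at 20.
- Miyaura borylation of the C–Cl bond (Pd2(dba)3, XPhos, B2pin2, KOAc, dioxane, 100 °C) gives (1S)-1-[3,4-bis(methoxymethoxy)-2-(3-methylbut-2-en-1-yl)phenyl]-3-[5-methoxy-4-(methoxymethoxy)-3-(3-methylbut-2-en-1-yl)-2-(4,4,5,5-tetramethyl-1,3,2-dioxaborolan-2-yl)phenyl]propan-1-ol F4.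
- Intramolecular Chan–Lam coupling (Cu(OAc)2, pyridine, O2, 4 Å molecular sieves, CH2Cl2, rt) closes ring C to 20; the C2–O bond is again untouched, so C2 stays (S).

Step 11 may fail because Brønsted acid can cyclise the o-prenyl phenols to dimethylchromans or open the 4'-oxygenated benzylic ether at C2. The fallback avoids protic acid by exchanging the protecting groups first. It sets out from 20 and comes back at 21.
- Et3SiOTf/2,2'-bipyridyl (CH2Cl2, 0 °C) converts the three aryl MOM ethers directly into (2S)-6-methoxy-8-(3-methylbut-2-en-1-yl)-7-(triethylsilyloxy)-2-[2-(3-methylbut-2-en-1-yl)-3,4-bis(triethylsilyloxy)phenyl]-3,4-dihydro-2H-chromene F5.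
- Bu4NF buffered with AcOH (THF, 0 °C) removes the silyl groups to give 21.

**Further compounds**
F1 | step 8 | 2-[3,4-bis(methoxymethoxy)-2-(3-methylbut-2-en-1-yl)phenyl]-4,4,5,5-tetramethyl-1,3,2-dioxaborolane | COCOc1ccc(B2OC(C)(C)C(C)(C)O2)c(CC=C(C)C)c1OCOC
F2 | step 8 | lithium (R)-boronate complex from 16 and F1 (B bears the pinacolato group, the ring-B aryl group and the carbamoyloxy-bearing C2) | CC(C)N(C(C)C)C(=O)O[C@H]([B-]1(OC(C)(C)C(C)(C)O1)c1ccc(OCOC)c(OCOC)c1CC=C(C)C)CCc1cc(OC)c(OCOC)c(CC=C(C)C)c1Cl.[Li+]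
F3 | step 8 | 2-{(1S)-1-[3,4-bis(methoxymethoxy)-2-(3-methylbut-2-en-1-yl)phenyl]-3-[2-chloro-5-methoxy-4-(methoxymethoxy)-3-(3-methylbut-2-en-1-yl)phenyl]propyl}-4,4,5,5-tetramethyl-1,3,2-dioxaborolane | CC1(C)OB(OC1(C)C)[C@H](c1ccc(OCOC)c(OCOC)c1CC=C(C)C)CCc1cc(OC)c(OCOC)c(CC=C(C)C)c1Cl
F4 | step 10 | (1S)-1-[3,4-bis(methoxymethoxy)-2-(3-methylbut-2-en-1-yl)phenyl]-3-[5-methoxy-4-(methoxymethoxy)-3-(3-methylbut-2-en-1-yl)-2-(4,4,5,5-tetramethyl-1,3,2-dioxaborolan-2-yl)phenyl]propan-1-ol | O[C@H](c1ccc(OCOC)c(OCOC)c1CC=C(C)C)CCc1cc(OC)c(OCOC)c(CC=C(C)C)c1B1OC(C)(C)C(C)(C)O1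
F5 | step 11 | (2S)-6-methoxy-8-(3-methylbut-2-en-1-yl)-7-(triethylsilyloxy)-2-[2-(3-methylbut-2-en-1-yl)-3,4-bis(triethylsilyloxy)phenyl]-3,4-dihydro-2H-chromene | COc1cc2c(c(CC=C(C)C)c1O[Si](CC)(CC)CC)O[C@H](c1ccc(O[Si](CC)(CC)CC)c(O[Si](CC)(CC)CC)c1CC=C(C)C)CC2
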